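**Plan**
Retrosynthesis: the three phenols are unmasked last (MOM ethers). Ring C is then cut at C3–C4 into two electrophiles, a racemic benzylic chloride at C3 and an S-2-pyridyl thioester at C4. Finally O1–C2 (Williamson), C2–C3 (chloromethyl carbenoid on the ring B ester) and C5'–prenyl (Stille) are cut.
Forward: ring B ester, prenylation, α-chloro ketone; union with the ring A phenol; reduction, saponification and activation of both termini; closure of ring C as the only ring-forming event; deprotection.
Enabling feature: C3 is benzylic to ring B and para to its 4'-methoxy group, so its C–Cl bond is readily given up to a planar, stabilised radical. C4 is an aroyl carbon on ring A, and the O1–C2 tether holds these two like-polarised carbons in a 1,6-relationship.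
Stereochemistry: C3, the only stereocentre, is set in the ring closure by a chiral bis(oxazoline)–nickel catalyst, stereoconvergently from the racemate and without base. Only one short, base-free step follows.

Key step: step 10

Remark 1: the sense of induction of a bis(oxazoline)–nickel catalyst in a ring closure cannot be derived with certainty. (R,R)-Ph-BOX is written, and its equally available antipode is used if a trial cyclisation gives the 3R series.
Remark 2: compound 1 is taken as a catalogue compound; it is otherwise one step away (monobromination of methyl 3,4-dihydroxybenzoate).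
Abbreviation: Ar = 4-methoxy-3-(methoxymethoxy)-5-(3-methylbut-2-en-1-yl)phenyl.

Step 1
Reactants: 1 methyl 3-bromo-4,5-dihydroxybenzoate
Product: 2 methyl 3-bromo-5-hydroxy-4-methoxybenzoate
Conditions: MeI (1.05 equiv), Li2CO3 (1.1 equiv), DMF, 45 °C
Reagents that add atoms: iodomethane, CI
Why: Williamson-type O-methylation under a weak base that should ionise only the 4-OH (para to the ester and ortho to bromine, hence the more acidic one), which gives the 4-methoxy/3-hydroxy pattern of ring B.

Step 2
Reactants: 2 methyl 3-bromo-5-hydroxy-4-methoxybenzoate
Product: 3 methyl 3-bromo-4-methoxy-5-(methoxymethoxy)benzoate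
Conditions: MOMCl, iPr2NEt, CH2Cl2, 0 °C to rt
Reagents that add atoms: chloromethyl methyl ether, COCCl
Why: O-alkylation of the remaining phenol (MOM protection) gives an acetal that is stable to palladium, organolithium, hydride and hydroxide and is removable later without base.

Step 3
Reactants: 3 methyl 3-bromo-4-methoxy-5-(methoxymethoxy)benzoate
Product: 4 methyl 4-methoxy-3-(methoxymethoxy)-5-(3-methylbut-2-en-1-yl)benzoate
Conditions: tributyl(3-methylbut-2-en-1-yl)stannane, Pd(PPh3)4 (5 mol %), DMF, 100 °C
Reagents that add atoms: tributyl(3-methylbut-2-en-1-yl)stannane, CCCC[Sn](CCCC)(CCCC)CC=C(C)C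
Why: Stille coupling, in which oxidative addition of zerovalent palladium into the aryl–bromine bond, transmetallation at the unsubstituted allyl terminus and reductive elimination should deliver the linear prenyl arene while ester, MOM ether and methyl ether stay inert.

Step 4
Reactants: 4 methyl 4-methoxy-3-(methoxymethoxy)-5-(3-methylbut-2-en-1-yl)benzoate
Product: 5 2-chloro-1-Ar-ethan-1-one
Conditions: ICH2Cl, MeLi·LiBr added slowly, THF, −78 °C; AcOH quench at −78 °C
Reagents that add atoms: chloroiodomethane, ClCI
Why: Ester homologation with a lithium carbenoid, in which chloromethyllithium made by iodine–lithium exchange in the presence of 4 adds once, the tetrahedral lithium alkoxide persists at −78 °C and the cold acid quench releases the α-chloro ketone, so that C2 and C3 arrive without any halogenating agent that would attack the prenyl group.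

Step 5
Reactants: 6 methyl 2,4,6-trihydroxybenzoate
Product: 7 methyl 2-hydroxy-4,6-bis(methoxymethoxy)benzoate
Conditions: MOMCl (2.1 equiv), iPr2NEt (2.5 equiv), CH2Cl2, 0 °C
Reagents that add atoms: chloromethyl methyl ether, COCCl
Why: Selective double MOM protection, which should stop at the bis-ether because the last ortho-OH is hydrogen-bonded to the ester carbonyl and is the least nucleophilic.

Step 6
Reactants: 5 2-chloro-1-Ar-ethan-1-one; 7 methyl 2-hydroxy-4,6-bis(methoxymethoxy)benzoate
Product: 8 methyl 2-(2-Ar-2-oxoethoxy)-4,6-bis(methoxymethoxy)benzoate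
Conditions: K2CO3, NaI (10 mol %), acetone, 45 °C
Reagents that add atoms: none
Why: Williamson ether synthesis with in situ Finkelstein exchange, in which the phenoxide of 7 displaces the activated primary halide of 5 to form O1–C2, while the mild carbonate base and moderate temperature hold back Dieckmann-type attack of the new methylene group on the hindered ester.

Step 7
Reactants: 8 methyl 2-(2-Ar-2-oxoethoxy)-4,6-bis(methoxymethoxy)benzoate
Product: 10 racemic 2-(2-Ar-2-hydroxyethoxy)-4,6-bis(methoxymethoxy)benzoic acid, via hydroxy ester 9 (not isolated)
Conditions: NaBH4, THF/MeOH, 0 °C; then aq KOH (10 equiv), 75 °C; 1 M HCl to pH 4 at 0 °C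
Reagents that add atoms: potassium hydroxide, [K+].[OH-]
Why: Borohydride reduction of the aryl ketone (racemic alcohol, whose configuration is erased later) followed in the same flask by saponification of the hindered benzoate, with reduction first so that no enolisable α-aryloxy ketone meets hot hydroxide, to which MOM ethers, prenyl group and β-aryloxy alcohol are stable.

Step 8
Reactants: 10 racemic 2-(2-Ar-2-hydroxyethoxy)-4,6-bis(methoxymethoxy)benzoic acid
Product: 11 racemic S-(pyridin-2-yl) 2-(2-Ar-2-hydroxyethoxy)-4,6-bis(methoxymethoxy)benzenecarbothioate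
Conditions: 2,2'-dipyridyl disulfide (1.1 equiv), PPh3 (1.1 equiv), CH2Cl2, 0 °C to rt
Reagents that add atoms: 2,2'-dipyridyl disulfide, c1ccc(nc1)SSc1ccccn1
Why: Oxidation–reduction condensation with PPh3 and a disulfide (the acid activation of the Corey–Nicolaou lactonisation), in which pyridinethiolate attacks the acyloxyphosphonium salt under neutral conditions and gives an acyl donor that, unlike the acid chloride, is not attacked by the neighbouring MOM ether and closes to the seven-membered lactone only on heating.

Step 9
Reactants: 11 racemic S-(pyridin-2-yl) 2-(2-Ar-2-hydroxyethoxy)-4,6-bis(methoxymethoxy)benzenecarbothioate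
Product: 12 racemic S-(pyridin-2-yl) 2-(2-Ar-2-chloroethoxy)-4,6-bis(methoxymethoxy)benzenecarbothioate
Conditions: 1-chloro-N,N,2-trimethylprop-1-en-1-amine (1.2 equiv), CH2Cl2, 0 °C to rt; concentrated and used crude
Reagents that add atoms: 1-chloro-N,N,2-trimethylprop-1-en-1-amine, CC(C)=C(Cl)N(C)C
Why: Deoxychlorination with an α-chloroenamine under neutral conditions, in which the alkoxyiminium chloride collapses at the p-methoxy-stabilised benzylic carbon without HCl that would harm MOM ethers or the prenyl group and leaves only an inert amide, so the labile chloride can be used without chromatography.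

Step 10
Reactants: 12 racemic S-(pyridin-2-yl) 2-(2-Ar-2-chloroethoxy)-4,6-bis(methoxymethoxy)benzenecarbothioate
Product: 13 (3S)-3-Ar-5,7-bis(methoxymethoxy)chroman-4-one
Conditions: NiCl2(dme) (10 mol %), (R,R)-Ph-BOX [(4R,4'R)-2,2'-(propane-2,2-diyl)bis(4-phenyl-4,5-dihydrooxazole), 12 mol %], Mn powder (3 equiv), 2,6-dimethylbenzoic acid (1.0 equiv), 3 Å MS, DMA/THF 3:7, 20 °C, 12 added by syringe pump over 10 h (final 0.01 M); pH 5 buffer work-up
Reagents that add atoms: none
Why: Proposed new method: zerovalent nickel carrying the chiral bis(oxazoline) inserts into the acyl–sulfur bond of 12, manganese reduces the acylnickel to the monovalent state, this abstracts the benzylic chlorine, and the planar benzylic radical is recaptured at nickel to give a seven-membered acyl(benzyl)nickelacycle of trivalent nickel that collapses by C–C reductive elimination, so two electrophilic carbons are joined without any carbanion or base. The closest known reaction types are the enantioconvergent nickel-catalysed reductive acyl cross-coupling of acid chlorides with racemic secondary benzylic chlorides and the nickel/manganese ketone synthesis from S-2-pyridyl thioesters and benzyl chlorides, both intermolecular; new here are the ring closure and a hindered aroyl thioester as partner of a chiral catalyst. Ring C closes in a formal 6-exo-trig mode, the benzylic carbon C3 bonding to the carbonyl carbon C4 whose C=O stays exocyclic. C3 is under catalyst control, because both enantiomers of 12 give the same radical and the face at which it binds to, and is eliminated from, the chiral nickel centre decides the configuration. The step needs ring closure over benzylic dimerisation (secured by the tether and slow addition), retention of the β-aryloxy group (the acylnickel in the same molecule should capture the radical faster than β-scission or β-elimination), no decarbonylation (20 °C, nitrogen ligand), and inert prenyl and MOM groups (no hydride, no strong acid). 2,6-Dimethylbenzoic acid protonates the released pyridinethiolate, so the configurationally labile α-aryl ketone never meets a base.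

Step 11
Reactants: 13 (3S)-3-Ar-5,7-bis(methoxymethoxy)chroman-4-one
Product: 14 (3S)-5,7,3'-trihydroxy-4'-methoxy-5'-prenylisoflavanone
Conditions: ZnBr2 (3.3 equiv), n-PrSH (6.6 equiv), CH2Cl2, 0 °C, 10–15 min; pH 5 buffer quench, acid-washed silica
Reagents that add atoms: none
Why: Lewis acid/thiol transacetalisation of the MOM ethers, in which the zinc-activated acetals are cleaved by the soft thiol within minutes at 0 °C without base or protic acid, so the prenyl group and the readily enolised C3 stereocentre should survive.

**Compound list**
1 | methyl 3-bromo-4,5-dihydroxybenzoate | COC(=O)c1cc(O)c(O)c(Br)c1 | starting material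
2 | methyl 3-bromo-5-hydroxy-4-methoxybenzoate | COC(=O)c1cc(O)c(OC)c(Br)c1 | intermediate
3 | methyl 3-bromo-4-methoxy-5-(methoxymethoxy)benzoate | COC(=O)c1cc(OCOC)c(OC)c(Br)c1 | intermediate
4 | methyl 4-methoxy-3-(methoxymethoxy)-5-(3-methylbut-2-en-1-yl)benzoate | COC(=O)c1cc(OCOC)c(OC)c(CC=C(C)C)c1 | intermediate
5 | 2-chloro-1-[4-methoxy-3-(methoxymethoxy)-5-(3-methylbut-2-en-1-yl)phenyl]ethan-1-one | ClCC(=O)c1cc(OCOC)c(OC)c(CC=C(C)C)c1 | intermediate
6 | methyl 2,4,6-trihydroxybenzoate | COC(=O)c1c(O)cc(O)cc1O | starting material
7 | methyl 2-hydroxy-4,6-bis(methoxymethoxy)benzoate | COC(=O)c1c(O)cc(OCOC)cc1OCOC | intermediate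
8 | methyl 2-(2-Ar-2-oxoethoxy)-4,6-bis(methoxymethoxy)benzoate (keto ester) | COC(=O)c1c(OCC(=O)c2cc(OCOC)c(OC)c(CC=C(C)C)c2)cc(OCOC)cc1OCOC | intermediate
9 | racemic methyl 2-(2-Ar-2-hydroxyethoxy)-4,6-bis(methoxymethoxy)benzoate (hydroxy ester, not isolated) | COC(=O)c1c(OCC(O)c2cc(OCOC)c(OC)c(CC=C(C)C)c2)cc(OCOC)cc1OCOC | intermediate
10 | racemic 2-(2-Ar-2-hydroxyethoxy)-4,6-bis(methoxymethoxy)benzoic acid | OC(=O)c1c(OCC(O)c2cc(OCOC)c(OC)c(CC=C(C)C)c2)cc(OCOC)cc1OCOC | intermediate
11 | racemic S-(pyridin-2-yl) 2-(2-Ar-2-hydroxyethoxy)-4,6-bis(methoxymethoxy)benzenecarbothioate | O=C(Sc1ccccn1)c1c(OCC(O)c2cc(OCOC)c(OC)c(CC=C(C)C)c2)cc(OCOC)cc1OCOC | intermediate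
12 | racemic S-(pyridin-2-yl) 2-(2-Ar-2-chloroethoxy)-4,6-bis(methoxymethoxy)benzenecarbothioate | O=C(Sc1ccccn1)c1c(OCC(Cl)c2cc(OCOC)c(OC)c(CC=C(C)C)c2)cc(OCOC)cc1OCOC | intermediate
13 | (3S)-3-[4-methoxy-3-(methoxymethoxy)-5-(3-methylbut-2-en-1-yl)phenyl]-5,7-bis(methoxymethoxy)chroman-4-one | COc1c(OCOC)cc([C@H]2COc3cc(OCOC)cc(OCOC)c3C2=O)cc1CC=C(C)C | intermediate
14 | (3S)-5,7,3'-trihydroxy-4'-methoxy-5'-prenylisoflavanone | COc1c(O)cc([C@H]2COc3cc(O)cc(O)c3C2=O)cc1CC=C(C)C | target

**Step count and risks**
Total step count: 11. Longest linear sequence: 10 (steps 1–4 and 6–11).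

Steps most likely to fail:

1. Step 10. Oxidative addition at the doubly ortho-substituted aroyl thioester may be too slow with the bulky chiral ligand. Benzylic dimerisation, loss of the aryloxy group from the radical, or poor facial selectivity at C3 could then take over.
 - The fallback sets out from 12 and returns at 13.
 - Ring closure with the less hindered achiral catalyst NiCl2(dme)/4,4'-di-tert-butyl-2,2'-bipyridine and Mn powder in DMA should give the racemic tri-MOM isoflavanone F1. This is the standard ketone synthesis from S-2-pyridyl thioesters and benzylic chlorides.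
 - Asymmetric transfer hydrogenation with dynamic kinetic resolution follows, using RuCl[(S,S)-TsDPEN](p-cymene) and HCO2H/Et3N. This reaction is established on isoflavanones: the amine racemises C3 and only the 3S ketone is reduced fast. It should give the cis-(3S,4S)-isoflavan-4-ol F2.
 - Oxidation with Dess–Martin periodinane in CH2Cl2 at 0 °C does not touch C3 and leads back to 13.

2. Step 11. The zinc-chelated ketone may enolise and erode the enantiomeric purity, the 7-O-acetal may cleave incompletely, or the thiol may add across the prenyl double bond.
 - The fallback sets out from 13 and returns at 14.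
 - The acetals are first exchanged for silyl ethers under non-acidic conditions (TMSOTf, 2,2'-bipyridyl, CH2Cl2, 0 °C) to give the tris(trimethylsilyl) ether F3.
 - F3 is then hydrolysed with water/THF at about pH 6 and rt, so that neither a thiol nor a chelating Lewis acid meets the free 5-hydroxy ketone.

3. Step 8. The free benzylic alcohol may interfere during acid activation, either by closing to the seven-membered lactone or by being converted into a pyridyl sulfide. Attack of the thiolate on the hindered acyl group may also be sluggish.
 - The fallback sets out from 10 and returns at 12, leaving out 11; the order of activation is inverted.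
 - 1-Chloro-N,N,2-trimethylprop-1-en-1-amine (2.3 equiv, CH2Cl2, −20 °C) converts both hydroxyl functions at once into the chloro acid chloride F4.
 - F4 is kept cold and intercepted at once with pyridine-2-thiol (1.0 equiv) and 2,6-lutidine at −40 °C, before the ortho MOM ether can attack the acyl chloride.

**Further compounds**
F1 | step 10 | racemic 3-Ar-5,7-bis(methoxymethoxy)chroman-4-one | COc1c(OCOC)cc(C2COc3cc(OCOC)cc(OCOC)c3C2=O)cc1CC=C(C)C
F2 | step 10 | cis-(3S,4S)-3-Ar-5,7-bis(methoxymethoxy)chroman-4-ol | COc1c(OCOC)cc([C@H]2COc3cc(OCOC)cc(OCOC)c3[C@H]2O)cc1CC=C(C)C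
F3 | step 11 | (3S)-3-[4-methoxy-5-(3-methylbut-2-en-1-yl)-3-(trimethylsilyloxy)phenyl]-5,7-bis(trimethylsilyloxy)chroman-4-one | COc1c(O[Si](C)(C)C)cc([C@H]2COc3cc(O[Si](C)(C)C)cc(O[Si](C)(C)C)c3C2=O)cc1CC=C(C)C
F4 | step 8 | racemic 2-(2-Ar-2-chloroethoxy)-4,6-bis(methoxymethoxy)benzoyl chloride | O=C(Cl)c1c(OCC(Cl)c2cc(OCOC)c(OC)c(CC=C(C)C)c2)cc(OCOC)cc1OCOC
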